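## Retrosynthetic overview

- The plan rests on ring A, the oxolane O1–C2(aryl)–C3(methyl)–C4–C5H2, whose C4 carries one exocyclic carbon, the carbinol C7'. Ring A plus C7' has the same six atoms as an oxan-3-one (ring B) in which C7' is the ring ketone sitting between C5 and C4.
- The C7'–aryl bond is cut back to a Weinreb amide on C4. The forward steps are aryllithium addition and then catalyst-controlled ketone reduction for 7'R.
- The amide comes from a photochemical Wolff contraction of the 4-diazo-oxan-3-one. C5 moves from the ketone carbon to C4, N2 leaves, MeNHOMe traps the ketene, and C-protonation sets C4.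
- The diazo group is installed by trifluoroacetyl-activated diazo transfer at the kinetic enolate. Ring B is closed by rhodium-carbenoid O–H insertion of a hydroxy diazoketone.
- C2 and C3 come from an asymmetric anti-crotylboration of veratraldehyde. Ring B is formed first and is then contracted to ring A.

Key step: step 9

Assumption: the (S)-phosphoric acid is taken to send the crotyl group to the Si face of an aryl aldehyde, mirroring the accepted sense in which the (R)-acid gives (R)-carbinols; the antipodal acid would be used if the sense proved opposite.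

## Route

Step 1
Reactants: 1 3,4-dimethoxybenzaldehyde (veratraldehyde); 2 (E)-crotylboronic acid pinacol ester
Product: 4 (1S,2S)-1-(3,4-dimethoxyphenyl)-2-methylbut-3-en-1-ol, via pinacol borate ester 3 (not isolated)
Conditions: (S)-3,3'-bis(2,4,6-triisopropylphenyl)-1,1'-binaphthyl-2,2'-diyl hydrogen phosphate [(S)-TRIP, 5 mol %], 4 Å MS, toluene, −30 °C; aq. NaHCO3 work-up
Reagents that add atoms: none
Why: Brønsted-acid-catalysed asymmetric crotylboration through a closed Zimmerman–Traxler chair, in which the E-crotyl geometry gives the anti relationship (the later C2/C3 trans pair) and the chiral phosphate, hydrogen-bonded to a boronate oxygen and the formyl hydrogen, opens the Si face of 1 so that both centres are set as 1S,2S.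

Step 2
Reactants: 4 (1S,2S)-1-(3,4-dimethoxyphenyl)-2-methylbut-3-en-1-ol
Product: 5 tert-butyl{[(1S,2S)-1-(3,4-dimethoxyphenyl)-2-methylbut-3-en-1-yl]oxy}dimethylsilane
Conditions: TBSCl, imidazole, DMF, rt
Reagents that add atoms: tert-butyldimethylsilyl chloride, CC(C)(C)[Si](C)(C)Cl
Why: Standard silyl ether formation masks the benzylic hydroxyl so that the later acid cannot lactonise and the borane, oxidant and chloroformate meet no free OH, with no stereocentre touched.

Step 3
Reactants: 5 tert-butyl{[(1S,2S)-1-(3,4-dimethoxyphenyl)-2-methylbut-3-en-1-yl]oxy}dimethylsilane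
Product: 7 (3S,4S)-4-[(tert-butyldimethylsilyl)oxy]-4-(3,4-dimethoxyphenyl)-3-methylbutan-1-ol, via B-alkyl-9-BBN adduct 6 (not isolated)
Conditions: 9-BBN (1.5 equiv), THF, 0 °C to rt; then NaOH, 30 % aq. H2O2, 0 °C
Reagents that add atoms: hydrogen peroxide, OO
Why: Anti-Markovnikov hydroboration–oxidation, in which the bulky dialkylborane places boron on the terminal carbon of the monosubstituted alkene and alkaline peroxide replaces it by OH without harm to the silyl ether or the arene.

Step 4
Reactants: 7 (3S,4S)-4-[(tert-butyldimethylsilyl)oxy]-4-(3,4-dimethoxyphenyl)-3-methylbutan-1-ol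
Product: 9 (3S,4S)-4-[(tert-butyldimethylsilyl)oxy]-4-(3,4-dimethoxyphenyl)-3-methylbutanoic acid, via aldehyde 8 (not isolated)
Conditions: TEMPO (20 mol %), PhI(OAc)2 (2.5 equiv), MeCN/H2O 1:1, rt
Reagents that add atoms: water, O
Why: Nitroxyl-catalysed oxidation takes the primary alcohol through aldehyde 8 and its hydrate to the acid under near-neutral, chlorine-free conditions that spare the electron-rich arene and the benzylic silyl ether, and the methyl-bearing centre is beta to the carbonyl and cannot epimerise.

Step 5
Reactants: 9 (3S,4S)-4-[(tert-butyldimethylsilyl)oxy]-4-(3,4-dimethoxyphenyl)-3-methylbutanoic acid; 10 trimethylsilyldiazomethane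
Product: 12 (4S,5S)-5-[(tert-butyldimethylsilyl)oxy]-1-diazo-5-(3,4-dimethoxyphenyl)-4-methylpentan-2-one, via mixed anhydride 11 (not isolated)
Conditions: ClCO2Et, Et3N, THF, −15 °C; then 10 (2 M in hexanes), MeCN, 0 °C to rt
Reagents that add atoms: none
Why: Arndt–Eistert-type acylation of a diazoalkane, in which the carbon of 10 attacks the acyl carbon of mixed anhydride 11 and the released ethyl carbonate strips the silyl group, giving the terminal diazoketone without exposing the acid-labile benzylic silyl ether to HCl.

Step 6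
Reactants: 12 (4S,5S)-5-[(tert-butyldimethylsilyl)oxy]-1-diazo-5-(3,4-dimethoxyphenyl)-4-methylpentan-2-one
Product: 13 (4S,5S)-1-diazo-5-(3,4-dimethoxyphenyl)-5-hydroxy-4-methylpentan-2-one
Conditions: Bu4NF/AcOH (1:1), THF, 0 °C to rt
Reagents that add atoms: none
Why: Fluoride-induced desilylation driven by the Si–F bond, buffered with AcOH so that no free alkoxide or basic fluoride attacks the diazoketone, which itself tolerates this weak acid at or below room temperature.

Step 7
Reactants: 13 (4S,5S)-1-diazo-5-(3,4-dimethoxyphenyl)-5-hydroxy-4-methylpentan-2-one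
Product: 14 (5S,6S)-6-(3,4-dimethoxyphenyl)-5-methyloxan-3-one
Conditions: Rh2(OAc)4 (1 mol %), CH2Cl2, rt, slow addition of 13
Reagents that add atoms: none
Why: Rhodium-carbenoid O–H insertion, in which loss of N2 gives an electrophilic carbenoid that the hydroxyl captures as an oxonium ylide and a proton shift closes the six-membered ring B faster than C–H insertion or arene cyclopropanation should compete, with both stereocentres as spectators.

Step 8
Reactants: 14 (5S,6S)-6-(3,4-dimethoxyphenyl)-5-methyloxan-3-one
Product: 17 (5S,6S)-4-diazo-6-(3,4-dimethoxyphenyl)-5-methyloxan-3-one, via lithium enolate 15 (not isolated), via trifluoroacetyl ketone 16 (not isolated)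
Conditions: LiN(SiMe3)2 (1.1 equiv), THF, −78 °C; CF3CO2CH2CF3, −78 °C; 5 % aq. HCl wash; then MsN3, Et3N, H2O (1 equiv), MeCN, rt
Reagents that add atoms: methanesulfonyl azide, CS(=O)(=O)N=[N+]=[N-]
Why: Detrifluoroacetylative (Regitz-type deacylative) diazo transfer, needed because a plain ketone enolate does not take up a diazo group cleanly: the lithium amide should remove the axial C4 proton rather than a C2 proton, whose enolate would be destabilised by the adjacent ring-oxygen lone pairs and cannot be chelated inside the ring, in line with the C4-selective kinetic enolisation known for oxan-3-one itself, and the trifluoroacetyl group then activates C4 for transfer from MsN3 and leaves as the N-mesyl amide.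

Step 9
Reactants: 17 (5S,6S)-4-diazo-6-(3,4-dimethoxyphenyl)-5-methyloxan-3-one; 18 N,O-dimethylhydroxylamine (free base)
Product: 21 (3R,4S,5S)-5-(3,4-dimethoxyphenyl)-N-methoxy-N,4-dimethyloxolane-3-carboxamide, via ketene 19 (not isolated), via amide enol 20 (not isolated)
Conditions: hν (365 nm LED), 18 (5 equiv), degassed THF, −40 °C; pH 7 phosphate buffer work-up
Reagents that add atoms: none
Why: Direct excitation of 17, whose ring locks the diazo and carbonyl groups s-Z, expels N2 while the oxanone C2–C3 bond shifts to the diazo carbon, so the oxygen-bearing methylene (C5 of ring A) becomes bonded to C4 and the former ketone carbon is pushed out as the ketene carbon of 19, the future C7'. This is the photochemical Wolff rearrangement of a cyclic 2-diazoketone with amine capture of the ketene, a known six-to-five ring contraction that also runs in oxacyclic diazoketones. Ring A is therefore closed not by cyclisation of a chain but by a 1,2-alkyl shift inside ring B, one C5–C4 bond being made as the C5–C7' bond breaks. Amine 18 adds to the ketene carbon in the ketene plane from the side of the unsubstituted C5H2 to give the E amide enol 20, and the one new stereocentre, C4, is set when 20 takes up a proton on carbon: the vicinal C3 methyl group screens the lower face more closely than the 1,3-related C2 aryl group screens the upper one, so the proton should enter anti to the methyl group and leave the carboxamide cis to it (4R in ring A locants, 3R in the name of 21), as in kinetic ketonisation of exocyclic enols. The step needs rearrangement to win over the 1,2-hydride shift from the neighbouring C–H (enone formation) and over carbene N–H insertion, which the s-Z geometry, 365 nm light that the veratryl group does not absorb, and the low temperature should secure. The cis amide is the less stable epimer, but 18 is a very weak base and the work-up is buffered at pH 7, so C4 should hold, and C2 and C3 are carried over unchanged.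

Step 10
Reactants: 21 (3R,4S,5S)-5-(3,4-dimethoxyphenyl)-N-methoxy-N,4-dimethyloxolane-3-carboxamide; 22 4-bromo-1,2-dimethoxybenzene
Product: 25 (3,4-dimethoxyphenyl)[(3R,4S,5S)-5-(3,4-dimethoxyphenyl)-4-methyloxolan-3-yl]methanone, via aryllithium 23 (not isolated), via lithium chelate 24 (not isolated)
Conditions: 22, n-BuLi, THF, −78 °C; then 21, −78 °C; AcOH/THF quench at −78 °C, pH 7 buffer
Reagents that add atoms: none
Why: Weinreb ketone synthesis, in which aryllithium 23 from bromine–lithium exchange adds once and the five-membered lithium chelate 24 holds until the cold acidic quench, so over-addition is excluded and the free ketone never meets base, which protects the cis C4 centre.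

Step 11
Reactants: 25 (3,4-dimethoxyphenyl)[(3R,4S,5S)-5-(3,4-dimethoxyphenyl)-4-methyloxolan-3-yl]methanone
Product: 27 (R)-(3,4-dimethoxyphenyl)[(3R,4S,5S)-5-(3,4-dimethoxyphenyl)-4-methyloxolan-3-yl]methanol (CNP0269167.1), via alkoxyborane 26 (not isolated)
Conditions: 2-methyl-CBS-oxazaborolidine (0.5 equiv, whichever enantiomer leads to 7'R), BH3·SMe2, THF, −20 °C, slow addition of 25; MeOH quench
Reagents that add atoms: none
Why: Corey–Bakshi–Shibata reduction, in which the aryl group acts as the larger ketone substituent and the chosen oxazaborolidine–borane complex delivers hydride to the Si face of C7' to give 7'R, a catalyst control that is needed because a Felkin–Anh analysis with C3 as the large group predicts 7'S for achiral hydrides, while the non-basic medium leaves the epimerisable C4 untouched.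

## Compound list

1 | 3,4-dimethoxybenzaldehyde | COc1ccc(C=O)cc1OC | starting material
2 | (E)-crotylboronic acid pinacol ester | C/C=C/CB1OC(C)(C)C(C)(C)O1 | starting material
3 | 2-{[(1S,2S)-1-(3,4-dimethoxyphenyl)-2-methylbut-3-en-1-yl]oxy}-4,4,5,5-tetramethyl-1,3,2-dioxaborolane | COc1ccc([C@@H](OB2OC(C)(C)C(C)(C)O2)[C@@H](C)C=C)cc1OC | intermediate
4 | (1S,2S)-1-(3,4-dimethoxyphenyl)-2-methylbut-3-en-1-ol | COc1ccc([C@@H](O)[C@@H](C)C=C)cc1OC | intermediate
5 | tert-butyl{[(1S,2S)-1-(3,4-dimethoxyphenyl)-2-methylbut-3-en-1-yl]oxy}dimethylsilane | COc1ccc([C@@H](O[Si](C)(C)C(C)(C)C)[C@@H](C)C=C)cc1OC | intermediate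
6 | 9-{(3S,4S)-4-[(tert-butyldimethylsilyl)oxy]-4-(3,4-dimethoxyphenyl)-3-methylbutyl}-9-borabicyclo[3.3.1]nonane | COc1ccc([C@@H](O[Si](C)(C)C(C)(C)C)[C@@H](C)CCB2C3CCCC2CCC3)cc1OC | intermediate
7 | (3S,4S)-4-[(tert-butyldimethylsilyl)oxy]-4-(3,4-dimethoxyphenyl)-3-methylbutan-1-ol | COc1ccc([C@@H](O[Si](C)(C)C(C)(C)C)[C@@H](C)CCO)cc1OC | intermediate
8 | (3S,4S)-4-[(tert-butyldimethylsilyl)oxy]-4-(3,4-dimethoxyphenyl)-3-methylbutanal | COc1ccc([C@@H](O[Si](C)(C)C(C)(C)C)[C@@H](C)CC=O)cc1OC | intermediate
9 | (3S,4S)-4-[(tert-butyldimethylsilyl)oxy]-4-(3,4-dimethoxyphenyl)-3-methylbutanoic acid | COc1ccc([C@@H](O[Si](C)(C)C(C)(C)C)[C@@H](C)CC(=O)O)cc1OC | intermediate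
10 | trimethylsilyldiazomethane | C[Si](C)(C)C=[N+]=[N-] | starting material
11 | (3S,4S)-4-[(tert-butyldimethylsilyl)oxy]-4-(3,4-dimethoxyphenyl)-3-methylbutanoic ethyl carbonic anhydride | COc1ccc([C@@H](O[Si](C)(C)C(C)(C)C)[C@@H](C)CC(=O)OC(=O)OCC)cc1OC | intermediate
12 | (4S,5S)-5-[(tert-butyldimethylsilyl)oxy]-1-diazo-5-(3,4-dimethoxyphenyl)-4-methylpentan-2-one | COc1ccc([C@@H](O[Si](C)(C)C(C)(C)C)[C@@H](C)CC(=O)C=[N+]=[N-])cc1OC | intermediate
13 | (4S,5S)-1-diazo-5-(3,4-dimethoxyphenyl)-5-hydroxy-4-methylpentan-2-one | COc1ccc([C@@H](O)[C@@H](C)CC(=O)C=[N+]=[N-])cc1OC | intermediate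
14 | (5S,6S)-6-(3,4-dimethoxyphenyl)-5-methyloxan-3-one | COc1ccc([C@H]2OCC(=O)C[C@@H]2C)cc1OC | intermediate
15 | lithium (5S,6S)-6-(3,4-dimethoxyphenyl)-5-methyl-5,6-dihydro-2H-pyran-3-olate | COc1ccc([C@H]2OCC([O-])=C[C@@H]2C)cc1OC.[Li+] | intermediate
16 | (5S,6S)-6-(3,4-dimethoxyphenyl)-5-methyl-4-(trifluoroacetyl)oxan-3-one, drawn as its ring enol | COc1ccc([C@H]2OCC(O)=C(C(=O)C(F)(F)F)[C@@H]2C)cc1OC | intermediate
17 | (5S,6S)-4-diazo-6-(3,4-dimethoxyphenyl)-5-methyloxan-3-one | COc1ccc([C@H]2OCC(=O)C(=[N+]=[N-])[C@@H]2C)cc1OC | intermediate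
18 | N,O-dimethylhydroxylamine | CNOC | starting material
19 | [(4S,5S)-5-(3,4-dimethoxyphenyl)-4-methyloxolan-3-ylidene]methanone (ketene) | COc1ccc([C@H]2OCC(=C=O)[C@@H]2C)cc1OC | intermediate
20 | (E)-[(4S,5S)-5-(3,4-dimethoxyphenyl)-4-methyloxolan-3-ylidene][methoxy(methyl)amino]methanol (amide enol, N on the C5H2 side) | COc1ccc([C@H]2OC/C(=C(\N(C)OC)O)[C@@H]2C)cc1OC | intermediate
21 | (3R,4S,5S)-5-(3,4-dimethoxyphenyl)-N-methoxy-N,4-dimethyloxolane-3-carboxamide | COc1ccc([C@H]2OC[C@H](C(=O)N(C)OC)[C@@H]2C)cc1OC | intermediate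
22 | 4-bromo-1,2-dimethoxybenzene | COc1ccc(Br)cc1OC | starting material
23 | 3,4-dimethoxyphenyllithium | COc1ccc([Li])cc1OC | intermediate
24 | lithium alkoxide of the tetrahedral adduct of 23 to 21 (hemiaminal carbon undefined) | COc1ccc([C@H]2OC[C@H](C([O-])(N(C)OC)c3ccc(OC)c(OC)c3)[C@@H]2C)cc1OC.[Li+] | intermediate
25 | (3,4-dimethoxyphenyl)[(3R,4S,5S)-5-(3,4-dimethoxyphenyl)-4-methyloxolan-3-yl]methanone | COc1ccc([C@H]2OC[C@H](C(=O)c3ccc(OC)c(OC)c3)[C@@H]2C)cc1OC | intermediate
26 | O-boranyl derivative (ROBH2) of 27 | COc1ccc([C@H]2OC[C@H]([C@@H](OB)c3ccc(OC)c(OC)c3)[C@@H]2C)cc1OC | intermediate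
27 | (R)-(3,4-dimethoxyphenyl)[(3R,4S,5S)-5-(3,4-dimethoxyphenyl)-4-methyloxolan-3-yl]methanol | COc1ccc([C@H]2OC[C@H]([C@@H](O)c3ccc(OC)c(OC)c3)[C@@H]2C)cc1OC | target

Total step count: 11. Longest linear sequence: 11 steps (1 to 27).

## Steps most likely to fail

**Step 9.**
- What may go wrong: poor facial selectivity when the small amine relays the proton to the amide enol. The C2 aryl group on the upper face competes with the C3 methyl group on the lower face. The excited diazoketone may also be diverted into the hydride shift.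
- Principle of the fallback: it separates the ring contraction from the setting of C4. It sets out from 17.
- Irradiation at 365 nm in methanol, the best-precedented trap, should give, through ketene 19, methyl (4S,5S)-5-(3,4-dimethoxyphenyl)-4-methyloxolane-3-carboxylate F1 as a mixture of C4 epimers.
- LiN(i-Pr)2 in THF at −78 °C converts both epimers into the same planar lithium ester enolate F2.
- F2 is protonated at −78 °C by the bulky 2,6-di-tert-butyl-4-methylphenol. This donor should feel the vicinal methyl group more strongly and give methyl (3R,4S,5S)-5-(3,4-dimethoxyphenyl)-4-methyloxolane-3-carboxylate F3.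
- AlMe3-promoted aminolysis of F3 with 18 in CH2Cl2 at 0 °C, a Lewis-acidic and non-enolising medium, comes back to the route at 21.

**Step 11.**
- What may go wrong: poor facial selectivity. The catalyst must work against the Felkin–Anh bias of the ring stereocentre, and the branched oxolanyl group is not much smaller than the aryl group.
- Principle of the fallback: it exchanges the roles of nucleophile and carbonyl substituent, so that the substrate bias works for the target. It sets out from 21.
- i-Bu2AlH in THF at −78 °C with a cold tartrate work-up should give (3R,4S,5S)-5-(3,4-dimethoxyphenyl)-4-methyloxolane-3-carbaldehyde F4, which is used crude.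
- F4 is treated at −78 °C with 3,4-dimethoxyphenylmagnesium bromide F5, made from 22 and Mg in THF.
- Both the Felkin–Anh model (C3 large) and the chelate through O1 place the aryl group on the face that gives 7'R. The sequence comes back at 27.

**Step 8.**
- What may go wrong: loss of regiocontrol in the enolisation. The C5 methyl group hinders C4 and may allow competing deprotonation at C2. The enolates may also equilibrate during the acylation.
- Principle of the fallback: it builds the C3–C4 enol derivative from the connectivity of the carbon chain, so no deprotonation has to choose a side. It sets out from 4 and bypasses steps 2 to 7.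
- NaH and methyl bromoacetate in THF give methyl {[(1S,2S)-1-(3,4-dimethoxyphenyl)-2-methylbut-3-en-1-yl]oxy}acetate F6.
- Petasis methylenation with Cp2TiMe2 in toluene at 70 °C gives 4-{(1S,2S)-1-[(2-methoxyprop-2-en-1-yl)oxy]-2-methylbut-3-en-1-yl}-1,2-dimethoxybenzene F7.
- Ring-closing metathesis with the second-generation Grubbs catalyst in toluene at 70 °C gives (2S,3S)-2-(3,4-dimethoxyphenyl)-5-methoxy-3-methyl-3,6-dihydro-2H-pyran F8. Its double bond can only lie between the oxanone carbons C3 and C4.
- C-Trifluoroacetylation of this enol ether with (CF3CO)2O and pyridine in CH2Cl2 gives 1-[(2S,3S)-2-(3,4-dimethoxyphenyl)-5-methoxy-3-methyl-3,6-dihydro-2H-pyran-4-yl]-2,2,2-trifluoroethan-1-one F9.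
- Mild hydrolysis with dilute HCl in THF comes back to the route at 16, which enters the second half of step 8.

## Further compounds

F1 | step 9 | methyl (4S,5S)-5-(3,4-dimethoxyphenyl)-4-methyloxolane-3-carboxylate (C4 epimer mixture) | COc1ccc([C@H]2OCC(C(=O)OC)[C@@H]2C)cc1OC
F2 | step 9 | lithium ester enolate of F1 | COc1ccc([C@H]2OCC(=C([O-])OC)[C@@H]2C)cc1OC.[Li+]
F3 | step 9 | methyl (3R,4S,5S)-5-(3,4-dimethoxyphenyl)-4-methyloxolane-3-carboxylate | COc1ccc([C@H]2OC[C@H](C(=O)OC)[C@@H]2C)cc1OC
F4 | step 11 | (3R,4S,5S)-5-(3,4-dimethoxyphenyl)-4-methyloxolane-3-carbaldehyde | COc1ccc([C@H]2OC[C@H](C=O)[C@@H]2C)cc1OC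
F5 | step 11 | 3,4-dimethoxyphenylmagnesium bromide | COc1ccc([Mg]Br)cc1OC
F6 | step 8 | methyl {[(1S,2S)-1-(3,4-dimethoxyphenyl)-2-methylbut-3-en-1-yl]oxy}acetate | COc1ccc([C@@H](OCC(=O)OC)[C@@H](C)C=C)cc1OC
F7 | step 8 | 4-{(1S,2S)-1-[(2-methoxyprop-2-en-1-yl)oxy]-2-methylbut-3-en-1-yl}-1,2-dimethoxybenzene | COc1ccc([C@@H](OCC(=C)OC)[C@@H](C)C=C)cc1OC
F8 | step 8 | (2S,3S)-2-(3,4-dimethoxyphenyl)-5-methoxy-3-methyl-3,6-dihydro-2H-pyran | COc1ccc([C@H]2OCC(OC)=C[C@@H]2C)cc1OC
F9 | step 8 | 1-[(2S,3S)-2-(3,4-dimethoxyphenyl)-5-methoxy-3-methyl-3,6-dihydro-2H-pyran-4-yl]-2,2,2-trifluoroethan-1-one | COc1ccc([C@H]2OCC(OC)=C(C(=O)C(F)(F)F)[C@@H]2C)cc1OC
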